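**Retrosynthetic overview**

1. Feature (abietane numbering): the isochroman ring C8–C7–O–C20–C10–C9 shares C7, C8, C9 and C10 with ring B (C5–C6–C7–C8–C9–C10). The two rings form a benzo-fused 2-oxabicyclo[2.2.2]octane, and its C7–C8 bond is the retron of a 2-arylethanol (C9–C10–C20–OH) condensing with an aldehyde (C7).
2. Key disconnection C7–C8: the C7 lactol of a ring-A aryl(hydroxymethyl)cyclohexyl acetaldehyde ionises to a cyclic oxocarbenium ion, and the aryl group on C10 closes ring B and the ether ring in one Friedel–Crafts event.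
3. Lactol ⇐ δ-lactone ⇐ 1,5-diol ⇐ ring-A diester; ring A by 6-exo Michael addition (C5–C10) of an arylacetate enolate to an enoate, with the C2 silyloxy centre steering C5 and C10.
4. Michael substrate ⇐ arylacetate (from 3-isopropylcatechol: methylation, ortho-lithiation/borylation, Pd coupling with methyl bromoacetate) + silyloxy iodide (from (S)-epichlorohydrin and prenyl Grignard, γ-attack), then alkene cleavage and Wittig.
5. Ring order: arene (bought) → ring A → ring B and ether ring together; end game: desilylation, thiolate demethylation with in-flask peracetylation, selective cleavage of the two aryl acetates.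

Key step: step 14

Remark: abietane numbering is used for all cyclic compounds; the target is read as (2S,5S,7S,10R), with the C2 acetate equatorial and on the face opposite to the C20 bridge, and H5 axial and anti to C20.

**Route**

Step 1
Reactants: 1 (S)-epichlorohydrin; 2 prenyl chloride
Product: 4 (S)-1-chloro-4,4-dimethylhex-5-en-2-ol, via prenylmagnesium chloride 3 (not isolated)
Conditions: Mg, THF, 0 °C; then 1, THF, −78 → 0 °C; aqueous work-up
Reagents that add atoms: none
Why: Grignard formation and epoxide opening, in which the allylic Grignard reagent reacts through its γ-carbon (SE2′) at the unhindered epoxide CH2, so the gem-dimethyl carbon (future C4) and a vinyl group (masked C5 aldehyde) are installed while the carbinol centre (future C2) is untouched and keeps the configuration of 1.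

Step 2
Reactants: 4 (S)-1-chloro-4,4-dimethylhex-5-en-2-ol
Product: 5 (S)-tert-butyl[(1-chloro-4,4-dimethylhex-5-en-2-yl)oxy]dimethylsilane
Conditions: TBSCl, imidazole, DMF, rt
Reagents that add atoms: tert-butyldimethylsilyl chloride, CC(C)(C)[Si](C)(C)Cl
Why: Standard silylation of a secondary alcohol; the TBS ether is chosen because it should survive the later enolate, hydride, oxidation and low-temperature Lewis acid steps.

Step 3
Reactants: 5 (S)-tert-butyl[(1-chloro-4,4-dimethylhex-5-en-2-yl)oxy]dimethylsilane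
Product: 6 (S)-tert-butyl[(1-iodo-4,4-dimethylhex-5-en-2-yl)oxy]dimethylsilane
Conditions: NaI, 2-butanone, reflux
Reagents that add atoms: sodium iodide, [Na+].[I-]
Why: Finkelstein exchange at the primary carbon, driven by precipitation of NaCl, gives the iodide needed for the enolate alkylation without touching the stereocentre.

Step 4
Reactants: 7 3-isopropylcatechol
Product: 8 1,2-dimethoxy-3-isopropylbenzene
Conditions: MeI, K2CO3, DMF, rt
Reagents that add atoms: iodomethane, CI
Why: Williamson etherification of both phenols gives methyl ethers that direct the lithiation, activate the arene for the key step and withstand every step up to the end game.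

Step 5
Reactants: 8 1,2-dimethoxy-3-isopropylbenzene
Product: 10 (2,3-dimethoxy-4-isopropylphenyl)boronic acid, via aryllithium 9 (not isolated)
Conditions: n-BuLi, TMEDA, Et2O, 0 °C → rt; B(OMe)3, −78 °C → rt; 1 M HCl
Reagents that add atoms: trimethyl borate, COB(OC)OC; water, O
Why: Directed ortho-metalation, in which the only ring position ortho to a methoxy group is C6 of 8 (the other methoxy group is flanked by the isopropyl group), so lithiation is regiospecific and borate trapping with hydrolysis gives the boronic acid.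

Step 6
Reactants: 10 (2,3-dimethoxy-4-isopropylphenyl)boronic acid
Product: 11 methyl 2-(2,3-dimethoxy-4-isopropylphenyl)acetate
Conditions: methyl bromoacetate, Pd(OAc)2 (3 mol%), P(o-tol)3 (9 mol%), K3PO4, THF/H2O, rt
Reagents that add atoms: methyl bromoacetate, COC(=O)CBr
Why: Suzuki–Miyaura-type sp2–sp3 coupling, in which oxidative addition of the α-bromo ester gives a palladium enolate that transmetalates with the arylboronate and reductively eliminates to the arylacetate, a known room-temperature route to arylacetic esters.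

Step 7
Reactants: 11 methyl 2-(2,3-dimethoxy-4-isopropylphenyl)acetate; 6 (S)-tert-butyl[(1-iodo-4,4-dimethylhex-5-en-2-yl)oxy]dimethylsilane
Product: 13 methyl (4R)-4-(tert-butyldimethylsilyloxy)-2-(2,3-dimethoxy-4-isopropylphenyl)-6,6-dimethyloct-7-enoate (both C2 epimers), via lithium enolate 12 (not isolated)
Conditions: LiHMDS, THF, −78 °C; then 6, DMPU, −78 °C → rt
Reagents that add atoms: none
Why: SN2 alkylation of the conjugated, weakly basic arylacetate enolate by the primary iodide forms the C10–C1 bond; the mixture at the benzylic carbon (future C10) is of no consequence because that centre is deprotonated again in step 10 (the descriptor at the silyloxy carbon changes from S to R only through the CIP priorities).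

Step 8
Reactants: 13 methyl (4R)-4-(tert-butyldimethylsilyloxy)-2-(2,3-dimethoxy-4-isopropylphenyl)-6,6-dimethyloct-7-enoate
Product: 15 methyl (4R)-4-(tert-butyldimethylsilyloxy)-2-(2,3-dimethoxy-4-isopropylphenyl)-6,6-dimethyl-7-oxoheptanoate (both C2 epimers), via vicinal diol 14 (not isolated)
Conditions: OsO4 (2 mol%), NaIO4, 2,6-lutidine, dioxane/H2O, rt
Reagents that add atoms: osmium tetroxide (catalytic, reoxidised by periodate), O=[Os](=O)(=O)=O; sodium periodate, [Na+].[O-]I(=O)(=O)=O
Why: Lemieux–Johnson oxidation (catalytic dihydroxylation, then periodate glycol cleavage) turns the vinyl group into the non-enolisable C5 aldehyde, and the osmium-based cleavage is preferred to ozone because it should leave the electron-rich dimethoxyarene untouched.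

Step 9
Reactants: 15 methyl (4R)-4-(tert-butyldimethylsilyloxy)-2-(2,3-dimethoxy-4-isopropylphenyl)-6,6-dimethyl-7-oxoheptanoate
Product: 16 dimethyl (2E,6R)-6-(tert-butyldimethylsilyloxy)-8-(2,3-dimethoxy-4-isopropylphenyl)-4,4-dimethylnon-2-enedioate (both C8 epimers)
Conditions: Ph3P=CHCO2Me, toluene, 90 °C
Reagents that add atoms: methyl (triphenylphosphoranylidene)acetate, COC(=O)C=P(c1ccccc1)(c1ccccc1)c1ccccc1
Why: Wittig olefination with a stabilised ylide should give the (E)-enoate from the hindered neopentyl aldehyde under neutral conditions that do not enolise the arylacetate.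

Step 10
Reactants: 16 dimethyl (2E,6R)-6-(tert-butyldimethylsilyloxy)-8-(2,3-dimethoxy-4-isopropylphenyl)-4,4-dimethylnon-2-enedioate
Product: 17 methyl (1R,2S,5S)-5-(tert-butyldimethylsilyloxy)-1-(2,3-dimethoxy-4-isopropylphenyl)-2-(2-methoxy-2-oxoethyl)-3,3-dimethylcyclohexane-1-carboxylate
Conditions: KOt-Bu (0.3 equiv), t-BuOH/THF, 0 °C → rt
Reagents that add atoms: none
Why: Intramolecular 6-exo-trig Michael addition under reversible alkoxide catalysis, in which both epimers of 16 give the same enolate, the gem-dimethyl group favours closure (Thorpe–Ingold effect), and the Michael/retro-Michael equilibrium should settle on the chair that carries the C2 silyloxy group, the C5 side chain and the C10 aryl group equatorial and only the smaller ester axial, so that the fixed C2 centre sets C5 (S) and C10 (R).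

Step 11
Reactants: 17 methyl (1R,2S,5S)-5-(tert-butyldimethylsilyloxy)-1-(2,3-dimethoxy-4-isopropylphenyl)-2-(2-methoxy-2-oxoethyl)-3,3-dimethylcyclohexane-1-carboxylate
Product: 18 2-[(1S,2R,4S)-4-(tert-butyldimethylsilyloxy)-2-(2,3-dimethoxy-4-isopropylphenyl)-2-(hydroxymethyl)-6,6-dimethylcyclohexyl]ethan-1-ol
Conditions: LiAlH4, THF, 0 °C → rt
Reagents that add atoms: none
Why: Hydride reduction of both methyl esters gives the 1,5-diol (C7–OH and C20–OH) without affecting the silyl ether or any stereocentre.

Step 12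
Reactants: 18 2-[(1S,2R,4S)-4-(tert-butyldimethylsilyloxy)-2-(2,3-dimethoxy-4-isopropylphenyl)-2-(hydroxymethyl)-6,6-dimethylcyclohexyl]ethan-1-ol
Product: 20 (4aS,7S,8aR)-7-(tert-butyldimethylsilyloxy)-8a-(2,3-dimethoxy-4-isopropylphenyl)-5,5-dimethyloctahydro-3H-isochromen-3-one, via lactol 19 (not isolated)
Conditions: TEMPO (20 mol%), PhI(OAc)2 (2.5 equiv), CH2Cl2, rt
Reagents that add atoms: none
Why: Oxidative lactonisation of a 1,5-diol, in which the sterically sensitive oxoammonium oxidant should take the unhindered C7 alcohol before the neopentyl C20 alcohol, the aldehyde is captured by the C20 hydroxyl as lactol 19, and a second oxidation gives the δ-lactone with the carbonyl at C7.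

Step 13
Reactants: 20 (4aS,7S,8aR)-7-(tert-butyldimethylsilyloxy)-8a-(2,3-dimethoxy-4-isopropylphenyl)-5,5-dimethyloctahydro-3H-isochromen-3-one
Product: 19 (4aS,7S,8aR)-7-(tert-butyldimethylsilyloxy)-8a-(2,3-dimethoxy-4-isopropylphenyl)-5,5-dimethyloctahydro-1H-isochromen-3-ol (C7 lactol in abietane numbering; both anomers)
Conditions: DIBAL-H (1.1 equiv), CH2Cl2, −78 °C; Rochelle salt
Reagents that add atoms: none
Why: Partial reduction of a lactone stops at the lactol because the tetrahedral aluminium hemiacetal is stable at −78 °C, and the anomeric mixture is irrelevant since C7 is ionised in the next step.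

Step 14
Reactants: 19 (4aS,7S,8aR)-7-(tert-butyldimethylsilyloxy)-8a-(2,3-dimethoxy-4-isopropylphenyl)-5,5-dimethyloctahydro-1H-isochromen-3-ol
Product: 22 (2S,5S,7S,10R)-2-(tert-butyldimethylsilyloxy)-7,20-epoxy-11,12-dimethoxyabieta-8,11,13-triene, via oxocarbenium ion 21 (not isolated)
Conditions: TMSOTf (0.3 equiv), 4 Å MS, CH2Cl2, −78 → −20 °C
Reagents that add atoms: none
Why: Activation of the anomeric hydroxyl ionises 19 to the six-membered oxocarbenium ion 21 (C7=O+–C20), and in its boat conformer the aryl group on C10, already axial on this ring because the ring is cis-fused to ring A, sits over C7 so that C8 attacks C7 and rearomatisation returns the acid. The closest known reaction is the oxa-Pictet–Spengler cyclisation of a 2-arylethanol hemiacetal, here with the aldehyde tethered through ring A as in Friedel–Crafts trapping of lactol-derived oxocarbenium ions by a pendant arene. Ring B (C5–C6–C7–C8–C9–C10) closes 6-exo-trig with respect to C7=O+, and the isochroman ring (C8–C7–O–C20–C10–C9) closes 6-endo-trig, so one C–C bond gives the bicyclo[2.2.2] core. C7 is the only new stereocentre and the bridge fixes it as S, because the arene can reach only the face of the ion on which it is held. The step needs regioselection on the arene and chemoselective ionisation: C8 is the only unsubstituted position ortho to C9 and is para to the C12 methoxy group, and a catalytic silyl triflate at low temperature should ionise the lactol without cleaving the secondary TBS ether. Reversible side equilibria (enol ether, lactol dimers) should drain into the product because the C–C bond formation is irreversible.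

Step 15
Reactants: 22 (2S,5S,7S,10R)-2-(tert-butyldimethylsilyloxy)-7,20-epoxy-11,12-dimethoxyabieta-8,11,13-triene
Product: 23 (2S,5S,7S,10R)-7,20-epoxy-11,12-dimethoxyabieta-8,11,13-trien-2-ol
Conditions: TBAF, THF, rt
Reagents that add atoms: none
Why: Fluoride-driven Si–O cleavage frees the C2 alcohol, and no other group in 22 responds to fluoride.

Step 16
Reactants: 23 (2S,5S,7S,10R)-7,20-epoxy-11,12-dimethoxyabieta-8,11,13-trien-2-ol
Product: 25 (2S,5S,7S,10R)-7,20-epoxyabieta-8,11,13-triene-2,11,12-triyl triacetate, via triol 24 (not isolated)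
Conditions: NaSEt (10 equiv), degassed DMF, 130 °C; then Ac2O, pyridine, DMAP, 0 °C → rt
Reagents that add atoms: acetic anhydride, CC(=O)OC(C)=O
Why: Thiolate SN2 demethylation attacks only the two O-methyl carbons (the bridged ether cannot be attacked at bridgehead C7 or neopentyl C20), and acetylation in the same flask traps the air-sensitive catecholate together with the C2 alcohol as a stable triacetate.

Step 17
Reactants: 25 (2S,5S,7S,10R)-7,20-epoxyabieta-8,11,13-triene-2,11,12-triyl triacetate
Product: 26 (2S,5S,7S,10R)-2-acetoxy-7,20-epoxyabieta-8,11,13-triene-11,12-diol (target)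
Conditions: N2H4·H2O (2.5 equiv), degassed THF, 0 °C → rt
Reagents that add atoms: none
Why: Chemoselective hydrazinolysis, in which aryl acetates are far better acyl donors (phenoxide leaving group) than a secondary alkyl acetate, so both phenols should be freed while the C2 acetate stays.

**Compound list**

1 | (S)-epichlorohydrin | ClC[C@@H]1CO1 | starting material
2 | prenyl chloride (1-chloro-3-methylbut-2-ene) | CC(C)=CCCl | starting material
3 | prenylmagnesium chloride | CC(C)=CC[Mg]Cl | intermediate
4 | (S)-1-chloro-4,4-dimethylhex-5-en-2-ol | ClC[C@@H](O)CC(C)(C)C=C | intermediate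
5 | (S)-tert-butyl[(1-chloro-4,4-dimethylhex-5-en-2-yl)oxy]dimethylsilane | ClC[C@@H](O[Si](C)(C)C(C)(C)C)CC(C)(C)C=C | intermediate
6 | (S)-tert-butyl[(1-iodo-4,4-dimethylhex-5-en-2-yl)oxy]dimethylsilane | IC[C@@H](O[Si](C)(C)C(C)(C)C)CC(C)(C)C=C | intermediate
7 | 3-isopropylcatechol | CC(C)c1cccc(O)c1O | starting material
8 | 1,2-dimethoxy-3-isopropylbenzene | COc1cccc(C(C)C)c1OC | intermediate
9 | (2,3-dimethoxy-4-isopropylphenyl)lithium | [Li]c1ccc(C(C)C)c(OC)c1OC | intermediate
10 | (2,3-dimethoxy-4-isopropylphenyl)boronic acid | OB(O)c1ccc(C(C)C)c(OC)c1OC | intermediate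
11 | methyl 2-(2,3-dimethoxy-4-isopropylphenyl)acetate | COC(=O)Cc1ccc(C(C)C)c(OC)c1OC | intermediate
12 | lithium enolate of 11 | [Li]OC(OC)=Cc1ccc(C(C)C)c(OC)c1OC | intermediate
13 | methyl (4R)-4-(tert-butyldimethylsilyloxy)-2-(2,3-dimethoxy-4-isopropylphenyl)-6,6-dimethyloct-7-enoate (both C2 epimers) | COC(=O)C(C[C@@H](O[Si](C)(C)C(C)(C)C)CC(C)(C)C=C)c1ccc(C(C)C)c(OC)c1OC | intermediate
14 | methyl (4R)-4-(tert-butyldimethylsilyloxy)-2-(2,3-dimethoxy-4-isopropylphenyl)-7,8-dihydroxy-6,6-dimethyloctanoate (epimers at C2 and C7) | COC(=O)C(C[C@@H](O[Si](C)(C)C(C)(C)C)CC(C)(C)C(O)CO)c1ccc(C(C)C)c(OC)c1OC | intermediate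
15 | methyl (4R)-4-(tert-butyldimethylsilyloxy)-2-(2,3-dimethoxy-4-isopropylphenyl)-6,6-dimethyl-7-oxoheptanoate (both C2 epimers) | COC(=O)C(C[C@@H](O[Si](C)(C)C(C)(C)C)CC(C)(C)C=O)c1ccc(C(C)C)c(OC)c1OC | intermediate
16 | dimethyl (2E,6R)-6-(tert-butyldimethylsilyloxy)-8-(2,3-dimethoxy-4-isopropylphenyl)-4,4-dimethylnon-2-enedioate (both C8 epimers) | COC(=O)C(C[C@@H](O[Si](C)(C)C(C)(C)C)CC(C)(C)/C=C/C(=O)OC)c1ccc(C(C)C)c(OC)c1OC | intermediate
17 | methyl (1R,2S,5S)-5-(tert-butyldimethylsilyloxy)-1-(2,3-dimethoxy-4-isopropylphenyl)-2-(2-methoxy-2-oxoethyl)-3,3-dimethylcyclohexane-1-carboxylate | CC(C)(C)[Si](C)(C)O[C@H]1CC(C)(C)[C@H](CC(=O)OC)[C@@](C1)(C(=O)OC)c1ccc(C(C)C)c(OC)c1OC | intermediate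
18 | 2-[(1S,2R,4S)-4-(tert-butyldimethylsilyloxy)-2-(2,3-dimethoxy-4-isopropylphenyl)-2-(hydroxymethyl)-6,6-dimethylcyclohexyl]ethan-1-ol | CC(C)(C)[Si](C)(C)O[C@H]1CC(C)(C)[C@H](CCO)[C@@](C1)(CO)c1ccc(C(C)C)c(OC)c1OC | intermediate
19 | (4aS,7S,8aR)-7-(tert-butyldimethylsilyloxy)-8a-(2,3-dimethoxy-4-isopropylphenyl)-5,5-dimethyloctahydro-1H-isochromen-3-ol (C7 lactol, both anomers) | CC(C)(C)[Si](C)(C)O[C@H]1CC(C)(C)[C@@H]2CC(O)OC[C@@]2(C1)c1ccc(C(C)C)c(OC)c1OC | intermediate
20 | (4aS,7S,8aR)-7-(tert-butyldimethylsilyloxy)-8a-(2,3-dimethoxy-4-isopropylphenyl)-5,5-dimethyloctahydro-3H-isochromen-3-one | CC(C)(C)[Si](C)(C)O[C@H]1CC(C)(C)[C@@H]2CC(=O)OC[C@@]2(C1)c1ccc(C(C)C)c(OC)c1OC | intermediate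
21 | cyclic oxocarbenium ion (C7=O+–C20) of 19, triflate | CC(C)(C)[Si](C)(C)O[C@H]1CC(C)(C)[C@@H]2CC=[O+]C[C@@]2(C1)c1ccc(C(C)C)c(OC)c1OC.[O-]S(=O)(=O)C(F)(F)F | intermediate
22 | (2S,5S,7S,10R)-2-(tert-butyldimethylsilyloxy)-7,20-epoxy-11,12-dimethoxyabieta-8,11,13-triene | CC(C)(C)[Si](C)(C)O[C@H]1CC(C)(C)[C@@H]2C[C@@H]3OC[C@@]2(C1)c1c3cc(C(C)C)c(OC)c1OC | intermediate
23 | (2S,5S,7S,10R)-7,20-epoxy-11,12-dimethoxyabieta-8,11,13-trien-2-ol | O[C@H]1CC(C)(C)[C@@H]2C[C@@H]3OC[C@@]2(C1)c1c3cc(C(C)C)c(OC)c1OC | intermediate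
24 | (2S,5S,7S,10R)-7,20-epoxyabieta-8,11,13-triene-2,11,12-triol | O[C@H]1CC(C)(C)[C@@H]2C[C@@H]3OC[C@@]2(C1)c1c3cc(C(C)C)c(O)c1O | intermediate
25 | (2S,5S,7S,10R)-7,20-epoxyabieta-8,11,13-triene-2,11,12-triyl triacetate | CC(=O)O[C@H]1CC(C)(C)[C@@H]2C[C@@H]3OC[C@@]2(C1)c1c3cc(C(C)C)c(OC(C)=O)c1OC(C)=O | intermediate
26 | (2S,5S,7S,10R)-2-acetoxy-7,20-epoxyabieta-8,11,13-triene-11,12-diol | CC(=O)O[C@H]1CC(C)(C)[C@@H]2C[C@@H]3OC[C@@]2(C1)c1c3cc(C(C)C)c(O)c1O | target

**Step count**

Total: 17 steps. Longest linear sequence: 14 steps (steps 4–17 from 7; equally steps 1–3 and 7–17 from 1).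

**Steps most likely to fail**

Step 14 (key step). The oxocarbenium ring may not reach the boat in which the aryl group lies over C7 before the ion is drained by proton loss to the enol ether, lactol self-condensation or acid-induced loss of the silyl group. The arene may also react slowly because both methoxy groups are twisted out of conjugation by their ortho neighbours. The fallback closes the two rings one after the other and sets out from diester 17. LiOH in THF/MeOH/H2O at rt should saponify only the unhindered side-chain ester and leave the axial ester on the quaternary carbon, giving the monoacid F1. Oxalyl chloride with catalytic DMF gives the acid chloride F2, and SnCl4 in CH2Cl2 at −78 → 0 °C should close ring B by Friedel–Crafts acylation at C8 to give the 7-oxo ester F3. LiAlH4 reduces ketone and ester to the 7,20-diol F4 (both C7 epimers). Catalytic camphorsulfonic acid in CH2Cl2 should ionise the para-methoxybenzylic C7 alcohol, and the C20 hydroxyl, which can reach the cation from one face only, closes the ether. The route is rejoined at 22.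

Step 10. The new C5–C10 bond joins a quaternary carbon to a neopentyl methine, so the Michael/retro-Michael balance may be unfavourable, or control of which C10 substituent (aryl or ester) takes the axial site may be poor. The fallback uses a smaller nucleophile and sets out from arylacetate 11 and iodide 6. Dimethylaluminium amide (AlMe3/NH4Cl, xylene, reflux) should convert 11 into the arylacetonitrile F5. LiHMDS-mediated alkylation with 6 gives the alkylated nitrile F6, OsO4/NaIO4 gives the aldehyde F7, and the stabilised ylide gives the cyano enoate F8. KOt-Bu in t-BuOH/THF should close ring A to the cyano ester F9; the linear nitrile is a slimmer nucleophile terminus and has a strong preference for the axial site at C10. DIBAL-H (excess, toluene, −78 → 0 °C, acidic work-up) reduces the ester to the alcohol and the nitrile to the aldehyde, giving the hydroxy aldehyde F10, and NaBH4 in MeOH gives diol 18, where the route is rejoined.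

Step 16. Cleavage of the second, doubly flanked methyl ether may be incomplete. The C7–O bond may open through a para-quinone methide once the C12 phenoxide exists at high temperature, and the catecholate may oxidise before it is acetylated. The fallback reverses the order of events and sets out from alcohol 23. Ac2O/pyridine/DMAP gives the 2-acetate F11, and BBr3 in CH2Cl2 at −78 → 0 °C cleaves both aryl methyl ethers by the Lewis acid pathway while the alkyl acetate is kept. This leads directly to target 26; a C7–O bond opened by the Lewis acid is expected to reclose on work-up because the C20 oxygen stays next to the C7 cation.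

**Further compounds**

F1 | step 14 | 2-[(1S,2R,4S)-4-(tert-butyldimethylsilyloxy)-2-(2,3-dimethoxy-4-isopropylphenyl)-2-(methoxycarbonyl)-6,6-dimethylcyclohexyl]acetic acid | CC(C)(C)[Si](C)(C)O[C@H]1CC(C)(C)[C@H](CC(=O)O)[C@@](C1)(C(=O)OC)c1ccc(C(C)C)c(OC)c1OC
F2 | step 14 | acid chloride of F1 | CC(C)(C)[Si](C)(C)O[C@H]1CC(C)(C)[C@H](CC(=O)Cl)[C@@](C1)(C(=O)OC)c1ccc(C(C)C)c(OC)c1OC
F3 | step 14 | methyl (2S,5S,10R)-2-(tert-butyldimethylsilyloxy)-11,12-dimethoxy-7-oxoabieta-8,11,13-trien-20-oate | CC(C)(C)[Si](C)(C)O[C@H]1CC(C)(C)[C@@H]2CC(=O)c3cc(C(C)C)c(OC)c(OC)c3[C@]2(C1)C(=O)OC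
F4 | step 14 | (2S,5S,10R)-2-(tert-butyldimethylsilyloxy)-11,12-dimethoxyabieta-8,11,13-triene-7,20-diol (both C7 epimers) | CC(C)(C)[Si](C)(C)O[C@H]1CC(C)(C)[C@@H]2CC(O)c3cc(C(C)C)c(OC)c(OC)c3[C@]2(C1)CO
F5 | step 10 | 2-(2,3-dimethoxy-4-isopropylphenyl)acetonitrile | N#CCc1ccc(C(C)C)c(OC)c1OC
F6 | step 10 | (4R)-4-(tert-butyldimethylsilyloxy)-2-(2,3-dimethoxy-4-isopropylphenyl)-6,6-dimethyloct-7-enenitrile (both C2 epimers) | N#CC(C[C@@H](O[Si](C)(C)C(C)(C)C)CC(C)(C)C=C)c1ccc(C(C)C)c(OC)c1OC
F7 | step 10 | (4R)-4-(tert-butyldimethylsilyloxy)-2-(2,3-dimethoxy-4-isopropylphenyl)-6,6-dimethyl-7-oxoheptanenitrile (both C2 epimers) | N#CC(C[C@@H](O[Si](C)(C)C(C)(C)C)CC(C)(C)C=O)c1ccc(C(C)C)c(OC)c1OC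
F8 | step 10 | methyl (2E,6R)-6-(tert-butyldimethylsilyloxy)-8-cyano-8-(2,3-dimethoxy-4-isopropylphenyl)-4,4-dimethyloct-2-enoate (both C8 epimers) | N#CC(C[C@@H](O[Si](C)(C)C(C)(C)C)CC(C)(C)/C=C/C(=O)OC)c1ccc(C(C)C)c(OC)c1OC
F9 | step 10 | methyl 2-[(1S,2R,4S)-4-(tert-butyldimethylsilyloxy)-2-cyano-2-(2,3-dimethoxy-4-isopropylphenyl)-6,6-dimethylcyclohexyl]acetate | CC(C)(C)[Si](C)(C)O[C@H]1CC(C)(C)[C@H](CC(=O)OC)[C@@](C1)(C#N)c1ccc(C(C)C)c(OC)c1OC
F10 | step 10 | (1R,2S,5S)-5-(tert-butyldimethylsilyloxy)-1-(2,3-dimethoxy-4-isopropylphenyl)-2-(2-hydroxyethyl)-3,3-dimethylcyclohexane-1-carbaldehyde | CC(C)(C)[Si](C)(C)O[C@H]1CC(C)(C)[C@H](CCO)[C@@](C1)(C=O)c1ccc(C(C)C)c(OC)c1OC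
F11 | step 16 | (2S,5S,7S,10R)-2-acetoxy-7,20-epoxy-11,12-dimethoxyabieta-8,11,13-triene | CC(=O)O[C@H]1CC(C)(C)[C@@H]2C[C@@H]3OC[C@@]2(C1)c1c3cc(C(C)C)c(OC)c1OC
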